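**Plan**

- Numbering used: C7 is the ketone carbon, C8 the stereocentre, C9 the methyl carbon; ring A is the 3,4,5-trimethoxyphenyl ring and ring B the 2,6-dimethoxyphenoxy ring.
- Retrosynthesis: cut the C7–ring A bond (Weinreb amide plus aryl Grignard), then the ring B–vinyl bond of the E-cinnamyl alcohol arm (Suzuki coupling), then the ring B O–C8 bond (phenol plus a C3 ester).
- Enabling feature: C8 carries C9H3, H, the ring-B ether oxygen and the C7 carbonyl carbon. That is the pattern left when H2 adds across C8=C9 of a 2-aryloxyacrylic acid whose carboxyl carbon is C7.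
- Forward order: aryl ether/acrylate, free acid, hydrogenation, Weinreb amide, side-chain coupling, aryl ketone, desilylation. Both benzene rings are bought; no ring is formed.
- Stereochemistry: the single stereocentre C8 (R) comes from the catalyst-controlled hydrogenation; the E alkene comes from the boronate with retention.

Key step: step 3

Remark on the chemistry: the CIP order at C8 is O > C7 > C9 > H in the target and in every intermediate from 7 onward, so the descriptor stays R throughout. Which ligand antipode gives R in step 3 is not assumed; it is to be fixed in a pilot run.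

**Route**

Step 1
Reactants: 1 4-bromo-2,6-dimethoxyphenol; 2 ethyl 2,3-dibromopropanoate
Product: 4 ethyl 2-(4-bromo-2,6-dimethoxyphenoxy)prop-2-enoate, via β-bromo α-aryloxy ester 3 (not isolated)
Conditions: K2CO3 (3 equiv), acetone, reflux
Reagents that add atoms: none
Why: Williamson-type SN2 displacement of the ester-activated α-bromide by the potassium phenoxide should give 3, whose acidic α-hydrogen and β-bromide then undergo E1cB dehydrobromination to the captodative acrylate (substitution–elimination of a 2,3-dibromopropanoate with a phenol).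

Step 2
Reactants: 4 ethyl 2-(4-bromo-2,6-dimethoxyphenoxy)prop-2-enoate
Product: 6 2-(4-bromo-2,6-dimethoxyphenoxy)prop-2-enoic acid, via lithium 2-aryloxyacrylate 5 (not isolated)
Conditions: LiOH·H2O, THF/H2O (3:1), 0 °C → rt; then 1 M HCl to pH 3, 0 °C
Reagents that add atoms: lithium hydroxide, [Li+].[OH-]
Why: Ester saponification (BAc2) should occur at the unhindered ethyl ester while the aryl vinyl ether and the aryl bromide are inert to hydroxide; brief cold acidification frees the acid without hydrolysing the electron-poor enol ether.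

Step 3
Reactants: 6 2-(4-bromo-2,6-dimethoxyphenoxy)prop-2-enoic acid
Product: 7 (R)-2-(4-bromo-2,6-dimethoxyphenoxy)propanoic acid
Conditions: H2 (6 atm), [Ir(cod)(SIPHOX)]BArF (1 mol%, ligand antipode chosen for R), Et3N (0.5 equiv), MeOH, rt
Reagents that add atoms: none
Why: The carboxylate of 6 binds the cationic iridium dihydride and holds the C8=C9 enol-ether alkene in the spiro P,N pocket; migratory insertion most plausibly puts hydride on C8 while C9 stays on iridium in a five-membered carboxylate-chelated metallacycle, and hydrogenolysis of that Ir–C9 bond forms the second C–H bond. The closest known reaction type is the Ir–spiro phosphine-oxazoline (or Rh/Ru–diphosphine) asymmetric hydrogenation of α-aryloxy and α-alkoxy α,β-unsaturated carboxylic acids and of α-substituted acrylic acids. No ring is closed and no skeletal bond is formed. The only new stereocentre, C8, is set under catalyst control by the chiral ligand with the carboxylate as anchoring group; the ligand antipode that gives R is to be fixed in a pilot run by chiral HPLC against a reference sample of known configuration. The step needs facial selectivity at a 1,1-disubstituted alkene and chemoselectivity over the aryl C–Br bond: the bulky 2,6-dimethoxyaryloxy group on C8 differentiates the two faces, the homogeneous iridium catalyst does not insert into the aryl bromide, and the styrenyl alkene is introduced only later.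

Step 4
Reactants: 7 (R)-2-(4-bromo-2,6-dimethoxyphenoxy)propanoic acid
Product: 8 (R)-2-(4-bromo-2,6-dimethoxyphenoxy)-N-methoxy-N-methylpropanamide
Conditions: MeNHOMe·HCl, EDC·HCl, HOBt (cat.), N-methylmorpholine, CH2Cl2, 0 °C → rt
Reagents that add atoms: N,O-dimethylhydroxylamine hydrochloride, CNOC.Cl
Why: Carbodiimide-mediated amide coupling at 0 °C should give the Weinreb amide with C8 untouched, since an α-aryloxy acid has no oxazolone pathway and the weak tertiary amine does not enolise the activated acyl species.

Step 5
Reactants: 8 (R)-2-(4-bromo-2,6-dimethoxyphenoxy)-N-methoxy-N-methylpropanamide; 9 (E)-3-(tert-butyldimethylsilyloxy)prop-1-enylboronic acid pinacol ester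
Product: 10 (R,E)-2-[4-(3-(tert-butyldimethylsilyloxy)prop-1-enyl)-2,6-dimethoxyphenoxy]-N-methoxy-N-methylpropanamide
Conditions: Pd(dppf)Cl2·CH2Cl2 (5 mol%), K3PO4, 1,4-dioxane/H2O (5:1), 80 °C
Reagents that add atoms: none
Why: Suzuki–Miyaura coupling of the aryl bromide (both ortho positions are CH) with the E-alkenyl boronate should proceed with retention of alkene geometry; aqueous phosphate does not deprotonate C8 of the amide, and the Weinreb amide and TBS ether are inert to the conditions.

Step 6
Reactants: 10 (R,E)-2-[4-(3-(tert-butyldimethylsilyloxy)prop-1-enyl)-2,6-dimethoxyphenoxy]-N-methoxy-N-methylpropanamide; 11 5-bromo-1,2,3-trimethoxybenzene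
Product: 14 (R,E)-2-[4-(3-(tert-butyldimethylsilyloxy)prop-1-enyl)-2,6-dimethoxyphenoxy]-1-(3,4,5-trimethoxyphenyl)propan-1-one, via 3,4,5-trimethoxyphenylmagnesium bromide 12 (not isolated), via bromomagnesium N-methoxy hemiaminal chelate 13 (not isolated)
Conditions: 11, Mg, I2 (cat.), THF, reflux; then 10, THF, −20 → 0 °C; sat. aq. NH4Cl, 0 °C
Reagents that add atoms: none
Why: Weinreb ketone synthesis: the Grignard reagent 12 from magnesium insertion into 11 adds once to the amide to give the five-membered N-methoxy chelate 13, which resists further addition and enolisation and collapses to the ketone only on the mild aqueous quench, so C8 should keep its configuration.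

Step 7
Reactants: 14 (R,E)-2-[4-(3-(tert-butyldimethylsilyloxy)prop-1-enyl)-2,6-dimethoxyphenoxy]-1-(3,4,5-trimethoxyphenyl)propan-1-one
Product: 15 (R,E)-2-[4-(3-hydroxyprop-1-enyl)-2,6-dimethoxyphenoxy]-1-(3,4,5-trimethoxyphenyl)propan-1-one (CNP0171423.1)
Conditions: HF·pyridine, pyridine, THF, 0 °C → rt
Reagents that add atoms: none
Why: Fluoride-mediated desilylation under pyridine-buffered HF should cleave the primary allylic TBS ether while avoiding both a basic medium that would enolise the α-aryloxy ketone at C8 and a strong acid that would ionise the electron-rich cinnamyl alcohol.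

**Compound list**

1 | 4-bromo-2,6-dimethoxyphenol | COc1cc(Br)cc(OC)c1O | starting material
2 | ethyl 2,3-dibromopropanoate | CCOC(=O)C(Br)CBr | starting material
3 | ethyl 3-bromo-2-(4-bromo-2,6-dimethoxyphenoxy)propanoate (racemic) | CCOC(=O)C(CBr)Oc1c(OC)cc(Br)cc1OC | intermediate
4 | ethyl 2-(4-bromo-2,6-dimethoxyphenoxy)prop-2-enoate | C=C(Oc1c(OC)cc(Br)cc1OC)C(=O)OCC | intermediate
5 | lithium 2-(4-bromo-2,6-dimethoxyphenoxy)prop-2-enoate | C=C(Oc1c(OC)cc(Br)cc1OC)C(=O)[O-].[Li+] | intermediate
6 | 2-(4-bromo-2,6-dimethoxyphenoxy)prop-2-enoic acid | C=C(Oc1c(OC)cc(Br)cc1OC)C(=O)O | intermediate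
7 | (R)-2-(4-bromo-2,6-dimethoxyphenoxy)propanoic acid | C[C@@H](Oc1c(OC)cc(Br)cc1OC)C(=O)O | intermediate
8 | (R)-2-(4-bromo-2,6-dimethoxyphenoxy)-N-methoxy-N-methylpropanamide | C[C@@H](Oc1c(OC)cc(Br)cc1OC)C(=O)N(C)OC | intermediate
9 | (E)-3-(tert-butyldimethylsilyloxy)prop-1-enylboronic acid pinacol ester | CC(C)(C)[Si](C)(C)OC/C=C/B1OC(C)(C)C(C)(C)O1 | starting material
10 | (R,E)-2-[4-(3-(tert-butyldimethylsilyloxy)prop-1-enyl)-2,6-dimethoxyphenoxy]-N-methoxy-N-methylpropanamide | C[C@@H](Oc1c(OC)cc(/C=C/CO[Si](C)(C)C(C)(C)C)cc1OC)C(=O)N(C)OC | intermediate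
11 | 5-bromo-1,2,3-trimethoxybenzene | COc1cc(Br)cc(OC)c1OC | starting material
12 | 3,4,5-trimethoxyphenylmagnesium bromide | COc1cc([Mg]Br)cc(OC)c1OC | intermediate
13 | bromomagnesium alkoxide of the tetrahedral N-methoxy-N-methyl hemiaminal from 10 and 12 (C8 R, hemiaminal carbon undefined) | COc1cc(C(O[Mg]Br)(N(C)OC)[C@@H](C)Oc2c(OC)cc(/C=C/CO[Si](C)(C)C(C)(C)C)cc2OC)cc(OC)c1OC | intermediate
14 | (R,E)-2-[4-(3-(tert-butyldimethylsilyloxy)prop-1-enyl)-2,6-dimethoxyphenoxy]-1-(3,4,5-trimethoxyphenyl)propan-1-one | COc1cc(C(=O)[C@@H](C)Oc2c(OC)cc(/C=C/CO[Si](C)(C)C(C)(C)C)cc2OC)cc(OC)c1OC | intermediate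
15 | (R,E)-2-[4-(3-hydroxyprop-1-enyl)-2,6-dimethoxyphenoxy]-1-(3,4,5-trimethoxyphenyl)propan-1-one | COc1cc(C(=O)[C@@H](C)Oc2c(OC)cc(/C=C/CO)cc2OC)cc(OC)c1OC | target

**Step count**

Total steps: 7. Longest linear sequence: 7 steps (1 → 4 → 6 → 7 → 8 → 10 → 14 → 15); compounds 2, 9 and 11 enter as bought materials.

**Steps most likely to fail, with fallbacks**

Step 1. The hindered phenoxide may react sluggishly, or it may add in conjugate fashion to an acrylate formed by early dehydrobromination of 2, which would place the aryloxy group on C9 instead of C8. The fallback sets out from 1. O-Alkylation with ethyl bromoacetate (K2CO3, DMF) should give ethyl 2-(4-bromo-2,6-dimethoxyphenoxy)acetate F1. Claisen condensation of its enolate with diethyl oxalate (NaOEt, Et2O/EtOH) should give diethyl 2-(4-bromo-2,6-dimethoxyphenoxy)-3-oxobutanedioate F2 as its sodium enolate. Treatment of that enolate with aqueous formaldehyde and K2CO3 (hydroxymethylation at C8, then loss of the oxalyl unit) introduces the C9 methylene unambiguously and comes back to the route at 4.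

Step 3. Facial discrimination at the 1,1-disubstituted enol-ether alkene may be insufficient, or turnover may be slow because the two ortho methoxy groups crowd the metal. The fallback takes C8 from the chiral pool and sets out from 1. Mitsunobu etherification with ethyl (S)-lactate (PPh3, DIAD, THF, 0 °C → rt) inverts the lactate carbon and should give ethyl (R)-2-(4-bromo-2,6-dimethoxyphenoxy)propanoate F3. Saponification with LiOH in THF/H2O at 0 °C comes back to the route at 7. The same material serves as the configurational reference for the pilot hydrogenation.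

Step 6. Acyl substitution by the electron-rich aryl Grignard reagent may be slow enough that deprotonation at C8 competes, which would erode the enantiomeric purity or leave unreacted amide. The fallback changes the acyl electrophile and sets out from 10. DIBAL-H reduction (THF, −78 °C) should give (R,E)-2-[4-(3-(tert-butyldimethylsilyloxy)prop-1-enyl)-2,6-dimethoxyphenoxy]propanal F4, used crude and cold. Addition of 12 at −78 °C, fast at an aldehyde, should give (2R,E)-2-[4-(3-(tert-butyldimethylsilyloxy)prop-1-enyl)-2,6-dimethoxyphenoxy]-1-(3,4,5-trimethoxyphenyl)propan-1-ol F5 as a mixture of C7 epimers. Dess–Martin oxidation buffered with NaHCO3 (CH2Cl2, 0 °C) removes the C7 stereocentre and comes back to the route at 14.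

**Further compounds**

F1 | step 1 | ethyl 2-(4-bromo-2,6-dimethoxyphenoxy)acetate | CCOC(=O)COc1c(OC)cc(Br)cc1OC
F2 | step 1 | diethyl 2-(4-bromo-2,6-dimethoxyphenoxy)-3-oxobutanedioate | CCOC(=O)C(=O)C(Oc1c(OC)cc(Br)cc1OC)C(=O)OCC
F3 | step 3 | ethyl (R)-2-(4-bromo-2,6-dimethoxyphenoxy)propanoate | CCOC(=O)[C@@H](C)Oc1c(OC)cc(Br)cc1OC
F4 | step 6 | (R,E)-2-[4-(3-(tert-butyldimethylsilyloxy)prop-1-enyl)-2,6-dimethoxyphenoxy]propanal | C[C@@H](Oc1c(OC)cc(/C=C/CO[Si](C)(C)C(C)(C)C)cc1OC)C=O
F5 | step 6 | (2R,E)-2-[4-(3-(tert-butyldimethylsilyloxy)prop-1-enyl)-2,6-dimethoxyphenoxy]-1-(3,4,5-trimethoxyphenyl)propan-1-ol | COc1cc(C(O)[C@@H](C)Oc2c(OC)cc(/C=C/CO[Si](C)(C)C(C)(C)C)cc2OC)cc(OC)c1OC
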